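**Retrosynthetic overview**
1. Feature: in target 13 (chromone numbering O1, C2, C3, C4=O, C4a, C5–OH, C6–C8, C8a) the unbranched C15 chain sits on C2. C2 is the electrophilic β-carbon of the C2=C3–C4=O enone of the pyranone ring, and an odd C15 chain is palmitic acid (C16) less CO2.
2. C2=C3 double bond ⇒ racemic chromanone 11; dehydrogenation is the last step.
3. C2–C1′ bond ⇒ 5-hydroxychromone 4 plus pentadecyl radical 9. The radical is released at a cathode from N-hydroxyphthalimide palmitate 8, which is made from palmitic acid 5 and 6.
4. Ring order: the benzene ring is bought with 1. The pyranone ring is the only ring made, and it is closed in step 1 (C2 from amide acetal 2, O1–C2 bond by addition–elimination) before the chain is attached.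

Key step: step 3

Remark: the target has no stereocentre. The C2 centre that appears in 11 is carried as the racemate and disappears in step 4.

**Step 1**
Reactants: 1 2,6-dihydroxyacetophenone; 2 N,N-dimethylformamide dimethyl acetal
Product: 4 5-hydroxychromone, via enaminone 3 (not isolated)
Conditions: 2 (1.3 equiv), toluene, 85 °C; evaporate; conc. HCl, CH2Cl2, 40 °C
Reagents that add atoms: none
Why: This is the enaminone route to chromones: the acidic acetyl CH3 condenses with the amide acetal, acid then lets either of the two equivalent phenol oxygens attack the β-carbon with loss of dimethylamine (addition–elimination), and the second hydroxyl remains as the chelated C5–OH, so no regiochemical question arises.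

**Step 2**
Reactants: 5 palmitic acid; 6 N-hydroxyphthalimide
Product: 8 1,3-dioxoisoindolin-2-yl hexadecanoate (N-hydroxyphthalimide palmitate), via O-acylisourea 7 (not isolated)
Conditions: N,N'-diisopropylcarbodiimide (1.1 equiv), DMAP (0.1 equiv), CH2Cl2, 0 °C to rt
Reagents that add atoms: none
Why: In this Steglich-type carbodiimide esterification the O-acylisourea 7 is intercepted by the acidic N–OH of 6 under DMAP catalysis, and the crystalline ester should be freed from the urea by filtration and a short silica plug.

**Step 3**
Reactants: 4 5-hydroxychromone; 8 N-hydroxyphthalimide palmitate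
Product: 11 (±)-5-hydroxy-2-pentadecylchroman-4-one, via pentadecyl radical 9 (not isolated), via C3 adduct radical 10 (not isolated)
Conditions: undivided cell, graphite-felt cathode, sacrificial Zn anode, nBu4NBF4 (0.1 M), AcOH (2 equiv per 8), DMA, 30 °C, Ar; 4 (1 equiv, 0.25 M), 8 (2.5 equiv, in portions); constant current at low current density, about 2.2 F per mol of 8
Reagents that add atoms: none
Why: The cathode delivers one electron to the phthalimide unit of 8 (wave near −1.3 V vs SCE), the N–O bond of the radical anion breaks, and CO2 is lost to leave the primary, nucleophilic pentadecyl radical 9. Radical 9 attacks C2 of 4, the β-carbon of the C2=C3–C4=O enone whose acceptor orbital is lowered by the C5–OH···O=C4 hydrogen bond, and the resulting ketone-stabilised C3 radical 10 is much easier to reduce than 8, so it takes up the second electron at once and is protonated at C3 by AcOH. The closest known reaction type is the reductive decarboxylative Giese addition of N-hydroxyphthalimide esters to enones and chromones, run at a cathode or with a photoredox catalyst. No ring is closed, and the single new stereocentre C2 arises on a flat achiral acceptor without any controlling element, hence as a racemate, which is harmless because step 4 returns C2 to sp2. Site selectivity for C2 over C3 and the arene is secured by the polarity match between a nucleophilic radical and the enone β-carbon and by the fact that only C2 attack gives a carbonyl-conjugated radical, while electrode selectivity is secured by the gap of several hundred millivolts between the waves of 8 and 4, by electron transfer to 8 from any chromone radical anion that does form, and by the zinc anode, which is oxidised far more easily than the free phenol. AcOH keeps the C5 phenol protonated so that it is not acylated by 8, and since a primary radical adds only slowly to a β-oxygenated enone, 4 is kept concentrated and limiting while the cheap ester is fed in excess, so that radicals lost to hydrogen abstraction or dimerisation cost only palmitate.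

**Step 4**
Reactants: 11 (±)-5-hydroxy-2-pentadecylchroman-4-one
Product: 13 5-hydroxy-2-pentadecylchromone (target), via 3-iodochromanone 12 (not isolated)
Conditions: I2 (0.2 equiv), DMSO, 120 °C
Reagents that add atoms: none
Why: This is the iodine/DMSO dehydrogenation used for flavanone-to-flavone oxidation: the ketone can enolise only toward C3, iodination there gives 12, thermal loss of HI across C2–C3 gives the conjugated pyranone, DMSO turns HI back into I2, and the racemic C2 centre is erased.

**Compound list**
1 | 2,6-dihydroxyacetophenone | CC(=O)c1c(O)cccc1O | starting material
2 | N,N-dimethylformamide dimethyl acetal | COC(OC)N(C)C | starting material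
3 | (E)-3-(dimethylamino)-1-(2,6-dihydroxyphenyl)prop-2-en-1-one | CN(C)/C=C/C(=O)c1c(O)cccc1O | intermediate
4 | 5-hydroxychromone (5-hydroxy-4H-chromen-4-one) | O=c1ccoc2cccc(O)c12 | intermediate
5 | palmitic acid (hexadecanoic acid) | CCCCCCCCCCCCCCCC(=O)O | starting material
6 | N-hydroxyphthalimide | O=C1c2ccccc2C(=O)N1O | starting material
7 | O-palmitoyl-N,N'-diisopropylisourea | CCCCCCCCCCCCCCCC(=O)OC(=NC(C)C)NC(C)C | intermediate
8 | 1,3-dioxoisoindolin-2-yl hexadecanoate (N-hydroxyphthalimide palmitate) | CCCCCCCCCCCCCCCC(=O)ON1C(=O)c2ccccc2C1=O | intermediate
9 | pentadecyl radical | CCCCCCCCCCCCCC[CH2] | intermediate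
10 | 5-hydroxy-4-oxo-2-pentadecylchroman-3-yl radical (racemic at C2) | CCCCCCCCCCCCCCCC1[CH]C(=O)c2c(O)cccc2O1 | intermediate
11 | (±)-5-hydroxy-2-pentadecylchroman-4-one (racemic at C2) | CCCCCCCCCCCCCCCC1CC(=O)c2c(O)cccc2O1 | intermediate
12 | 5-hydroxy-3-iodo-2-pentadecylchroman-4-one (racemic, configuration at C2 and C3 not defined) | CCCCCCCCCCCCCCCC1Oc2cccc(O)c2C(=O)C1I | intermediate
13 | 5-hydroxy-2-pentadecyl-4H-chromen-4-one | CCCCCCCCCCCCCCCc1cc(=O)c2c(O)cccc2o1 | target

**Step count**
Total steps: 4. Longest linear sequence: 3 steps (1 → 4 → 11 → 13, or equally 5 → 8 → 11 → 13).

**Steps most likely to fail**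

Step 3.
- Risk: addition of the primary radical to the β-oxygenated enone may be too slow to compete with hydrogen abstraction from the medium and with radical dimerisation. The chromone itself may also be reduced once the ester near the cathode is depleted.
- Fallback: the pyranone ring is built around the chain by polar chemistry instead of adding the chain to the finished ring.
- It sets out from 1. Deprotonation with LiN(SiMe3)2 (4 equiv, THF, −78 °C) is followed by Claisen-type C-acylation of the lithium enolate with commercial palmitoyl chloride (CCCCCCCCCCCCCCCC(=O)Cl). This direct-acylation variant of the Baker–Venkataraman route should give 1-(2,6-dihydroxyphenyl)octadecane-1,3-dione F1.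
- Cyclodehydration (cat. H2SO4, AcOH, 100 °C) closes the O1–C2 bond and comes back to the route at 13, so steps 3 and 4 are bypassed.

Step 4.
- Risk: electrophilic iodination of the phenol-activated positions C6 and C8 may compete with iodination at C3. Loss of HI may also be sluggish because H-2 is not benzylic, unlike in a flavanone.
- Fallback: the phenol is masked, and halogenation and elimination are run as separate, base-driven operations.
- It sets out from 11. Acetylation (Ac2O, pyridine, cat. DMAP, 60 °C) should give 5-acetoxy-2-pentadecylchroman-4-one F2.
- Pyridinium tribromide (CH2Cl2, rt) brominates the only enolisable position to give 5-acetoxy-3-bromo-2-pentadecylchroman-4-one F3.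
- Li2CO3 and LiBr (DMF, 100 °C) eliminate HBr to give 5-acetoxy-2-pentadecylchromone F4.
- K2CO3 in MeOH (rt) removes the acetate and comes back to the route at 13.

Step 1.
- Risk: the amide acetal may O-methylate the phenols, or the condensation at the doubly chelated acetyl group may stay incomplete.
- Fallback: the C2 carbon is introduced by a base-mediated Claisen formylation with an ester instead of an amide acetal.
- It sets out from 1. NaH (4 equiv) and ethyl formate (THF, 0 °C to rt), followed by acidification, should give the β-keto aldehyde as its cyclic hemiacetal, 2,5-dihydroxychroman-4-one F5.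
- Acid-catalysed dehydration (cat. HCl, AcOH, 80 °C) comes back to the route at 4.

**Further compounds**
F1 | step 3 | 1-(2,6-dihydroxyphenyl)octadecane-1,3-dione | CCCCCCCCCCCCCCCC(=O)CC(=O)c1c(O)cccc1O
F2 | step 4 | 5-acetoxy-2-pentadecylchroman-4-one (racemic) | CCCCCCCCCCCCCCCC1CC(=O)c2c(OC(C)=O)cccc2O1
F3 | step 4 | 5-acetoxy-3-bromo-2-pentadecylchroman-4-one (racemic, configuration at C2 and C3 not defined) | CCCCCCCCCCCCCCCC1Oc2cccc(OC(C)=O)c2C(=O)C1Br
F4 | step 4 | 5-acetoxy-2-pentadecylchromone | CCCCCCCCCCCCCCCc1cc(=O)c2c(OC(C)=O)cccc2o1
F5 | step 1 | 2,5-dihydroxychroman-4-one (racemic hemiacetal) | OC1CC(=O)c2c(O)cccc2O1
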